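**Plan**
- Retrosynthesis: the last cut removes three benzyl ethers and the 5''-methyl ether. The key cut opens ring C of unit 2 (the 8''-linked 7''-methoxyflavone, double-primed locants) at O1''–C8a'', C4''–C4a'' and O1''–C2'', giving a C4a''–C8a'' aryne and an arylpropiolic acid. The C6–C8'' biaryl bond is then cut to a 6-borylated acacetin dibenzyl ether and an iodinated o-silylaryl triflate.
- Enabling feature: in unit 2 the ring oxygen O1'' sits on C8a'' (beside the biaryl carbon C8'') and the acyl carbon C4'' sits on C4a'' (beside the 5''-oxygen). This is where a carboxylate oxygen and its acyl group end up when the carboxylate attacks a 3-alkoxyaryne at the carbon remote from the alkoxy group.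
- Forward order: the benzene ring of unit 2 is prepared as a silyl triflate from 1-bromo-3,5-dimethoxybenzene (steps 1–4). Unit 1 is taken complete from acacetin (steps 5–8). Suzuki coupling joins them (step 9), ring C of unit 2 is closed last (step 11), and one Lewis-acid step frees the phenols (step 12).
- Stereochemistry: the target has no stereocentre; the C6–C8'' axis is formed without control.

Key step: step 11

Assumption: the target structure gives no descriptor for the hindered C6–C8'' axis, so the biaryl is made as the racemic mixture of atropisomers.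

**Step 1**
Reactants: 1 1-bromo-3,5-dimethoxybenzene
Product: 3 2-bromo-4,6-dimethoxybenzaldehyde, via aryl iminium salt 2 (not isolated)
Conditions: POCl3, DMF, 0 °C to 90 °C; then aq. NaOAc
Reagents that add atoms: N,N-dimethylformamide CN(C)C=O; water O
Why: Vilsmeier–Haack formylation, in which the chloroiminium electrophile should attack the carbon next to bromine (para to one methoxyl, ortho to the other) in preference to the more crowded carbon between the two methoxyls, the iminium salt being hydrolysed on work-up.

**Step 2**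
Reactants: 3 2-bromo-4,6-dimethoxybenzaldehyde
Product: 5 2-bromo-4,6-dimethoxyphenol, via aryl formate 4 (not isolated)
Conditions: mCPBA, CH2Cl2, 0 °C to rt; then K2CO3 (cat.), MeOH, rt
Reagents that add atoms: mCPBA O=C(OO)c1cccc(Cl)c1
Why: Baeyer–Villiger oxidation in its Dakin form, in which the electron-rich 2,4-dialkoxyaryl group migrates to oxygen to give the aryl formate and methanolysis then frees the phenol without touching the C–Br bond.

**Step 3**
Reactants: 5 2-bromo-4,6-dimethoxyphenol
Product: 8 4,6-dimethoxy-2-(trimethylsilyl)phenyl trifluoromethanesulfonate, via aryl trimethylsilyl ether 6 (not isolated), via lithium silylphenoxide 7 (not isolated)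
Conditions: (Me3Si)2NH, THF, reflux, evaporate; n-BuLi, THF, −78 °C; then Tf2O, −78 °C to rt
Reagents that add atoms: hexamethyldisilazane C[Si](C)(C)N[Si](C)(C)C; trifluoromethanesulfonic anhydride O=S(=O)(OS(=O)(=O)C(F)(F)F)C(F)(F)F
Why: O-silylation followed by bromine–lithium exchange sets off the 1,3 O-to-C silyl shift (retro-Brook rearrangement), and the lithium phenoxide so formed is triflated in the same flask, the standard entry to o-silylaryl triflates.

**Step 4**
Reactants: 8 4,6-dimethoxy-2-(trimethylsilyl)phenyl trifluoromethanesulfonate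
Product: 9 3-iodo-4,6-dimethoxy-2-(trimethylsilyl)phenyl trifluoromethanesulfonate
Conditions: N-iodosuccinimide, CF3CO2H (cat.), MeCN, rt
Reagents that add atoms: N-iodosuccinimide O=C1CCC(=O)N1I
Why: Electrophilic aromatic iodination at C3, which is ortho to the 4-methoxyl and para to the 6-methoxyl (the site at which 1-substituted 2,4-dimethoxybenzenes are halogenated), whereas the silyl-bearing carbon is meta to both methoxyls and next to the triflate, so ipso-desilylation should not compete.

**Step 5**
Reactants: 10 acacetin (5,7-dihydroxy-4'-methoxyflavone)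
Product: 11 7-O-benzylacacetin
Conditions: BnBr (1 equiv), K2CO3, acetone, reflux
Reagents that add atoms: benzyl bromide BrCc1ccccc1
Why: Williamson etherification, selective for O7 because the 5-OH is held in a hydrogen bond to the C4 carbonyl and is much less acidic and less accessible.

**Step 6**
Reactants: 11 7-O-benzylacacetin
Product: 12 7-O-benzyl-6-iodoacacetin
Conditions: BnMe3N ICl2, CaCO3, CH2Cl2/MeOH, rt
Reagents that add atoms: benzyltrimethylammonium dichloroiodate C[N+](C)(C)Cc1ccccc1.Cl[I-]Cl
Why: Electrophilic iodination with a dichloroiodate salt, for which the free chelated 5-OH of 5-hydroxy-7-alkoxyflavones directs the iodine to the ortho carbon C6 and not to C8, CaCO3 taking up the HCl formed.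

**Step 7**
Reactants: 12 7-O-benzyl-6-iodoacacetin
Product: 13 5,7-di-O-benzyl-6-iodoacacetin
Conditions: BnBr, K2CO3, DMF, 70 °C
Reagents that add atoms: benzyl bromide BrCc1ccccc1
Why: Williamson etherification of the chelated 5-OH under more forcing conditions, which caps the last phenol of unit 1 so that no phenoxide can intercept the aryne later.

**Step 8**
Reactants: 13 5,7-di-O-benzyl-6-iodoacacetin
Product: 14 5,7-bis(benzyloxy)-2-(4-methoxyphenyl)-6-(4,4,5,5-tetramethyl-1,3,2-dioxaborolan-2-yl)-4H-chromen-4-one
Conditions: pinacolborane, Et3N, Pd(OAc)2, 2-(dicyclohexylphosphino)biphenyl, dioxane, 80 °C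
Reagents that add atoms: pinacolborane CC1(C)OBOC1(C)C
Why: Palladium-catalysed Miyaura-type borylation of an aryl iodide with pinacolborane, run with a bulky dialkylbiarylphosphine because the iodide has two ortho alkoxy groups, under amine-base conditions that leave the flavone and the benzyl ethers alone.

**Step 9**
Reactants: 14 flavone 6-boronate; 9 3-iodo-4,6-dimethoxy-2-(trimethylsilyl)phenyl trifluoromethanesulfonate
Product: 15 3-[5,7-bis(benzyloxy)-2-(4-methoxyphenyl)-4-oxo-4H-chromen-6-yl]-4,6-dimethoxy-2-(trimethylsilyl)phenyl trifluoromethanesulfonate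
Conditions: Pd(OAc)2, SPhos, K3PO4, toluene/H2O, 90 °C
Reagents that add atoms: none
Why: Suzuki–Miyaura coupling in which zerovalent palladium should insert into the C–I bond of 9 far faster than into the doubly flanked C–OTf bond, with a ligand of the type that joins 2,6-dialkoxyarylboron reagents to di-ortho-substituted halides and a fluoride-free base that spares the silyl/triflate pair, the new axis forming as a racemate.

**Step 10**
Reactants: 16 1-(benzyloxy)-4-iodobenzene; 17 propiolic acid
Product: 18 3-(4-benzyloxyphenyl)propiolic acid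
Conditions: Pd(PPh3)4 (cat.), DBU, DMSO, 35 °C; then aq. HCl
Reagents that add atoms: none
Why: Copper-free Sonogashira-type coupling of an aryl iodide with propiolic acid, run near room temperature so that the carboxylate salt of the product should not lose CO2.

**Step 11**
Reactants: 15 biaryl o-silylaryl triflate; 18 3-(4-benzyloxyphenyl)propiolic acid
Product: 21 5,7-bis(benzyloxy)-6-[2-(4-benzyloxyphenyl)-5,7-dimethoxy-4-oxo-4H-chromen-8-yl]-2-(4-methoxyphenyl)-4H-chromen-4-one, via aryne 19 (not isolated), via ynone caesium phenoxide 20 (not isolated)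
Conditions: CsF, THF (dilute), sealed tube, 125 °C
Reagents that add atoms: none
Why: CsF strips the SiMe3 group from C8a'' and triflate leaves from C4a'', giving aryne 19; the caesium carboxylate of 18 adds through oxygen to C8a'' (O1''–C8a''), the aryl anion left on C4a'' attacks the ester carbonyl, and the four-membered intermediate opens to the o-acylphenoxide 20 (C4''–C4a''), a net insertion of the aryne into the C–O bond of the acid. The closest known reaction type is this fluoride-mediated C–O insertion of arynes into carboxylic acids, which with arylpropiolic acids is known to run on to flavones. Ring C of unit 2 then closes by 6-endo-dig conjugate addition of the phenoxide oxygen to the aryl-bearing alkyne carbon (O1''–C2''); 5-exo attack at the carbon next to the carbonyl would be the anti-Michael mode and should stay minor. No stereocentre is created, so no element of stereocontrol is needed. The selectivity that matters is the site of carboxylate attack on the unsymmetrical aryne: the 5''-methoxyl beside C4a'' withdraws inductively and distorts the triple bond so that the nucleophile enters at the remote C8a'' and the negative charge develops beside the oxygen-bearing carbon, a bias that should outweigh the shielding of C8a'' by the neighbouring flavonyl ring for a small oxygen nucleophile. High temperature and dilution favour the intramolecular acyl shift over protonation of the aryl anion, and unit 1, a fully etherified flavone, offers no acidic or nucleophilic site to the aryne.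

**Step 12**
Reactants: 21 tri-O-benzyl 5''-O-methyl biflavone
Product: 22 5,7-dihydroxy-6-[5-hydroxy-2-(4-hydroxyphenyl)-7-methoxy-4-oxo-4H-chromen-8-yl]-2-(4-methoxyphenyl)-4H-chromen-4-one (CNP0290866.0)
Conditions: BCl3, C6HMe5, CH2Cl2, −78 °C to rt; then MeOH/H2O
Reagents that add atoms: none
Why: Lewis-acid ether cleavage in which BCl3 removes the benzyl ethers at low temperature while pentamethylbenzene traps the benzyl cations, and on warming cleaves only the methyl ether that can chelate boron to the C4'' carbonyl (5''-OMe), so the unchelated 7''- and 4'-methyl ethers should remain.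

**Compound list**
1 | 1-bromo-3,5-dimethoxybenzene | COc1cc(Br)cc(OC)c1 | starting material
2 | N-[(2-bromo-4,6-dimethoxyphenyl)methylidene]-N-methylmethanaminium chloride | C[N+](C)=Cc1c(Br)cc(OC)cc1OC.[Cl-] | intermediate
3 | 2-bromo-4,6-dimethoxybenzaldehyde | O=Cc1c(Br)cc(OC)cc1OC | intermediate
4 | 2-bromo-4,6-dimethoxyphenyl formate | O=COc1c(Br)cc(OC)cc1OC | intermediate
5 | 2-bromo-4,6-dimethoxyphenol | Oc1c(Br)cc(OC)cc1OC | intermediate
6 | (2-bromo-4,6-dimethoxyphenoxy)trimethylsilane | C[Si](C)(C)Oc1c(Br)cc(OC)cc1OC | intermediate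
7 | lithium 2,4-dimethoxy-6-(trimethylsilyl)phenoxide | [Li+].[O-]c1c(OC)cc(OC)cc1[Si](C)(C)C | intermediate
8 | 4,6-dimethoxy-2-(trimethylsilyl)phenyl trifluoromethanesulfonate | COc1cc(OC)c(OS(=O)(=O)C(F)(F)F)c([Si](C)(C)C)c1 | intermediate
9 | 3-iodo-4,6-dimethoxy-2-(trimethylsilyl)phenyl trifluoromethanesulfonate | COc1cc(OC)c(OS(=O)(=O)C(F)(F)F)c([Si](C)(C)C)c1I | intermediate
10 | acacetin (5,7-dihydroxy-2-(4-methoxyphenyl)-4H-chromen-4-one) | COc1ccc(cc1)-c1cc(=O)c2c(O)cc(O)cc2o1 | starting material
11 | 7-O-benzylacacetin (7-benzyloxy-5-hydroxy-2-(4-methoxyphenyl)-4H-chromen-4-one) | COc1ccc(cc1)-c1cc(=O)c2c(O)cc(OCc3ccccc3)cc2o1 | intermediate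
12 | 7-O-benzyl-6-iodoacacetin (7-benzyloxy-5-hydroxy-6-iodo-2-(4-methoxyphenyl)-4H-chromen-4-one) | COc1ccc(cc1)-c1cc(=O)c2c(O)c(I)c(OCc3ccccc3)cc2o1 | intermediate
13 | 5,7-di-O-benzyl-6-iodoacacetin (5,7-bis(benzyloxy)-6-iodo-2-(4-methoxyphenyl)-4H-chromen-4-one) | COc1ccc(cc1)-c1cc(=O)c2c(OCc3ccccc3)c(I)c(OCc3ccccc3)cc2o1 | intermediate
14 | 5,7-bis(benzyloxy)-2-(4-methoxyphenyl)-6-(4,4,5,5-tetramethyl-1,3,2-dioxaborolan-2-yl)-4H-chromen-4-one | COc1ccc(cc1)-c1cc(=O)c2c(OCc3ccccc3)c(B3OC(C)(C)C(C)(C)O3)c(OCc3ccccc3)cc2o1 | intermediate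
15 | 3-[5,7-bis(benzyloxy)-2-(4-methoxyphenyl)-4-oxo-4H-chromen-6-yl]-4,6-dimethoxy-2-(trimethylsilyl)phenyl trifluoromethanesulfonate | COc1ccc(cc1)-c1cc(=O)c2c(OCc3ccccc3)c(-c3c(OC)cc(OC)c(OS(=O)(=O)C(F)(F)F)c3[Si](C)(C)C)c(OCc3ccccc3)cc2o1 | intermediate
16 | 1-(benzyloxy)-4-iodobenzene | Ic1ccc(OCc2ccccc2)cc1 | starting material
17 | propiolic acid | OC(=O)C#C | starting material
18 | 3-(4-benzyloxyphenyl)propiolic acid | OC(=O)C#Cc1ccc(OCc2ccccc2)cc1 | intermediate
19 | 5,7-bis(benzyloxy)-6-(5,6-didehydro-2,4-dimethoxyphenyl)-2-(4-methoxyphenyl)-4H-chromen-4-one (aryne across C4a''–C8a'') | COc1ccc(cc1)-c1cc(=O)c2c(OCc3ccccc3)c(C3=C(OC)C=C(OC)C#C3)c(OCc3ccccc3)cc2o1 | intermediate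
20 | caesium 2-[5,7-bis(benzyloxy)-2-(4-methoxyphenyl)-4-oxo-4H-chromen-6-yl]-6-[3-(4-benzyloxyphenyl)prop-2-ynoyl]-3,5-dimethoxyphenolate | COc1ccc(cc1)-c1cc(=O)c2c(OCc3ccccc3)c(-c3c(OC)cc(OC)c(C(=O)C#Cc4ccc(OCc5ccccc5)cc4)c3[O-])c(OCc3ccccc3)cc2o1.[Cs+] | intermediate
21 | 5,7-bis(benzyloxy)-6-[2-(4-benzyloxyphenyl)-5,7-dimethoxy-4-oxo-4H-chromen-8-yl]-2-(4-methoxyphenyl)-4H-chromen-4-one | COc1ccc(cc1)-c1cc(=O)c2c(OCc3ccccc3)c(-c3c(OC)cc(OC)c4c(=O)cc(-c5ccc(OCc6ccccc6)cc5)oc34)c(OCc3ccccc3)cc2o1 | intermediate
22 | 5,7-dihydroxy-6-[5-hydroxy-2-(4-hydroxyphenyl)-7-methoxy-4-oxo-4H-chromen-8-yl]-2-(4-methoxyphenyl)-4H-chromen-4-one (CNP0290866.0) | COc1ccc(cc1)-c1cc(=O)c2c(O)c(-c3c(OC)cc(O)c4c(=O)cc(-c5ccc(O)cc5)oc34)c(O)cc2o1 | target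

**Step count**
Total: 12 steps. Longest linear sequence: 7 steps (steps 1, 2, 3, 4, 9, 11, 12 from compound 1; the acacetin branch through steps 5–8 is equally long).

**Steps most likely to fail**

Step 9 (biaryl coupling). The bond is made between a carbon flanked by two benzyloxy groups and a carbon flanked by a methoxyl and a SiMe3 group. Protodeboronation of the doubly ortho-alkoxylated boronate 14 may outrun transmetalation onto the crowded arylpalladium intermediate, so that no biaryl forms. The fallback is a Negishi coupling, which needs neither boron nor aqueous base. It sets out from iodide 13 and uses iodide 9 unchanged. Zinc dust with LiCl in THF at 40 °C should insert into the C–I bond of 13 to give [5,7-bis(benzyloxy)-2-(4-methoxyphenyl)-4-oxo-4H-chromen-6-yl]zinc iodide F1, an organozinc that tolerates the chromone carbonyl. Coupling of F1 with 9 (Pd2(dba)3, RuPhos, THF/NMP, 70 °C), in which only the C–I bond of 9 should react, rejoins the route at 15.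

Step 11 (aryne insertion and ring closure). The caesium arylpropiolate may lose CO2 at the temperature the insertion needs before the aryne captures it, or the ynone phenoxide may close through the wrong alkyne carbon. The fallback intercepts the same aryne with an acid that can do neither, commercial (E)-4-(benzyloxy)cinnamic acid. Setting out from 15, CsF in THF at 125 °C should give, by the same C–O insertion, the caesium 2'-oxidochalcone F2, which closes by 6-endo-trig oxa-Michael addition to the racemic flavanone F3; this is the known passage from arynes and cinnamic acids to 2-aryl-4-chromanones. Dehydrogenation of F3 with DDQ in dioxane at reflux introduces the C2''–C3'' double bond and returns to 21.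

Step 12 (global deprotection). Benzyl cations may escape the scavenger and alkylate the electron-rich rings, or the four ether cleavages may run at different rates and leave mixtures of partly protected products. The fallback removes the two kinds of ether separately. Setting out from 21, hydrogenolysis (H2, Pd/C, THF/MeOH, rt) should remove the three benzyl groups without forming any cation and give 5,7-dihydroxy-6-[2-(4-hydroxyphenyl)-5,7-dimethoxy-4-oxo-4H-chromen-8-yl]-2-(4-methoxyphenyl)-4H-chromen-4-one F4. AlCl3 in MeCN at 60 °C, which cleaves only a methoxyl peri to the flavone carbonyl, then gives target 22.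

**Further compounds**
F1 | step 9 | [5,7-bis(benzyloxy)-2-(4-methoxyphenyl)-4-oxo-4H-chromen-6-yl]zinc iodide | COc1ccc(cc1)-c1cc(=O)c2c(OCc3ccccc3)c([Zn]I)c(OCc3ccccc3)cc2o1
F2 | step 11 | caesium 2-[5,7-bis(benzyloxy)-2-(4-methoxyphenyl)-4-oxo-4H-chromen-6-yl]-6-[(E)-3-(4-benzyloxyphenyl)prop-2-enoyl]-3,5-dimethoxyphenolate | COc1ccc(cc1)-c1cc(=O)c2c(OCc3ccccc3)c(-c3c(OC)cc(OC)c(C(=O)/C=C/c4ccc(OCc5ccccc5)cc4)c3[O-])c(OCc3ccccc3)cc2o1.[Cs+]
F3 | step 11 | 5,7-bis(benzyloxy)-6-[2-(4-benzyloxyphenyl)-5,7-dimethoxy-4-oxochroman-8-yl]-2-(4-methoxyphenyl)-4H-chromen-4-one (racemic at C2'') | COc1ccc(cc1)-c1cc(=O)c2c(OCc3ccccc3)c(-c3c(OC)cc(OC)c4C(=O)CC(c5ccc(OCc6ccccc6)cc5)Oc34)c(OCc3ccccc3)cc2o1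
F4 | step 12 | 5,7-dihydroxy-6-[2-(4-hydroxyphenyl)-5,7-dimethoxy-4-oxo-4H-chromen-8-yl]-2-(4-methoxyphenyl)-4H-chromen-4-one | COc1ccc(cc1)-c1cc(=O)c2c(O)c(-c3c(OC)cc(OC)c4c(=O)cc(-c5ccc(O)cc5)oc34)c(O)cc2o1
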